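The route rests on disconnecting the bond between C2 of the dihydropyranone ring and C1' of the 4-(prenyloxy)phenyl ring. C2 is the β-carbon of the C4 ketone and bears the ring oxygen O1, so the flavanone is traced back to a flat, achiral chromone (C2=C3–C4=O). The key step, a rhodium-catalysed enantioselective 1,4-addition of 4-(prenyloxy)phenylboronic acid to 5-hydroxy-8-prenyl-7-silyloxychromone, forms this C–C bond and the only stereocentre (2S) in one operation under ligand control. The 8-prenyl group is installed earlier by a europium-catalysed Claisen–Cope shift of a 5-O-prenyl ether, directed by the C4=O/O5 chelate, and one desilylation completes the synthesis.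

Key step: step 5

Assumption 1: 5,7-dihydroxy-4H-chromen-4-one is taken as a purchasable starting material.
Assumption 2: the 2S configuration requires aryl delivery to the Re face of C2 of the chromone (O1, C3, H clockwise). The (S) antipode of the biaryl bisphosphine is chosen by analogy with (S)-BINAP-type ligands on cyclic enones; this sense is to be confirmed on the parent chromone, and the other antipode used if it is reversed.

Step 1
Reactants: 1 5,7-dihydroxy-4H-chromen-4-one
Product: 2 5-hydroxy-7-[(triisopropylsilyl)oxy]-4H-chromen-4-one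
Conditions: TIPSCl (1.05 equiv), imidazole (2.2 equiv), DMF, 0 °C to rt
Reagents that add atoms: triisopropylsilyl chloride, CC(C)[Si](Cl)(C(C)C)C(C)C
Why: Chemoselective O-silylation, because the 7-OH is the more acidic and unhindered phenol while the 5-OH is held in a hydrogen bond to C4=O and should stay free.

Step 2
Reactants: 2 5-hydroxy-7-[(triisopropylsilyl)oxy]-4H-chromen-4-one; 3 3-methylbut-2-en-1-ol (prenol)
Product: 4 5-[(3-methylbut-2-en-1-yl)oxy]-7-[(triisopropylsilyl)oxy]-4H-chromen-4-one
Conditions: PPh3 (1.5 equiv), DIAD (1.5 equiv), THF, 0 °C to rt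
Reagents that add atoms: none
Why: Mitsunobu etherification alkylates the chelated 5-phenol at the primary carbinol carbon of prenol under neutral conditions that leave the aryl silyl ether intact.

Step 3
Reactants: 4 5-[(3-methylbut-2-en-1-yl)oxy]-7-[(triisopropylsilyl)oxy]-4H-chromen-4-one
Product: 7 5-hydroxy-8-(3-methylbut-2-en-1-yl)-7-[(triisopropylsilyl)oxy]-4H-chromen-4-one, via ortho-dienone 5 (not isolated), via para-dienone 6 (not isolated)
Conditions: Eu(fod)3 (10 mol%), NaHCO3, PhCl, 85 °C
Reagents that add atoms: none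
Why: Tandem aromatic Claisen–Cope rearrangement, in which Eu(III) held in the C4=O/O5 chelate accelerates the [3,3] shift of the 5-O-prenyl group to C6 (reverse-prenyl dienone 5), a second [3,3] Cope shift carries it to C8, para to O5, with normal prenyl connectivity (dienone 6), and enolisation restores the 5-phenol; no stereocentre remains.

Step 4
Reactants: 8 (4-hydroxyphenyl)boronic acid; 9 1-bromo-3-methylbut-2-ene (prenyl bromide)
Product: 10 {4-[(3-methylbut-2-en-1-yl)oxy]phenyl}boronic acid
Conditions: K2CO3 (2 equiv), acetone, rt; then aq. NH4Cl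
Reagents that add atoms: none
Why: Williamson ether synthesis, SN2 attack of the phenoxide on the primary allylic bromide, with the boronic acid carried through as its borate and recovered on mild acidification.

Step 5
Reactants: 7 5-hydroxy-8-(3-methylbut-2-en-1-yl)-7-[(triisopropylsilyl)oxy]-4H-chromen-4-one; 10 {4-[(3-methylbut-2-en-1-yl)oxy]phenyl}boronic acid
Product: 11 (2S)-5-hydroxy-8-(3-methylbut-2-en-1-yl)-2-{4-[(3-methylbut-2-en-1-yl)oxy]phenyl}-7-[(triisopropylsilyl)oxy]-2,3-dihydro-4H-chromen-4-one
Conditions: [RhCl(C2H4)2]2 (2.5 mol%), (S)-MeO-F12-BIPHEP (5.5 mol%), aq. KOH (10 mol%), 10 (3 equiv), toluene/H2O 10:1, 35 °C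
Reagents that add atoms: none
Why: Rhodium-catalysed asymmetric conjugate addition of an arylboronic acid (Hayashi–Miyaura 1,4-addition): transmetalation of 10 to a bisphosphine–Rh–OH species gives an aryl–Rh(I) complex, the C2=C3 bond of 7 inserts so that the aryl group bonds to C2 and rhodium rests on C3/O4 as an oxa-π-allyl, and water protonates C3 and regenerates Rh–OH. The closest known reaction type is this same 1,4-addition of arylboronic acids to chromones to give flavanones, for which electron-poor atropisomeric bisphosphines are suited. No ring is closed; the existing pyranone ring only changes from chromone to chroman-4-one. The single new stereocentre C2 is set by catalyst control, the C2-symmetric ligand exposing the Re face of C2 of the flat, achiral chromone to the migrating aryl group, which gives 2S. The step needs 1,4- rather than 1,2-addition, no insertion into the two prenyl C=C bonds and no retro-oxa-Michael opening of the product; these are secured respectively by the vinylogous-ester character of the chromone reinforced by the 5-OH···O=C4 hydrogen bond, by the unactivated trisubstituted nature of the prenyl alkenes, and by using only catalytic hydroxide buffered by excess boronic acid.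

Step 6
Reactants: 11 (2S)-5-hydroxy-8-(3-methylbut-2-en-1-yl)-2-{4-[(3-methylbut-2-en-1-yl)oxy]phenyl}-7-[(triisopropylsilyl)oxy]-2,3-dihydro-4H-chromen-4-one
Product: 12 (2S)-5,7-dihydroxy-8-(3-methylbut-2-en-1-yl)-2-{4-[(3-methylbut-2-en-1-yl)oxy]phenyl}-2,3-dihydro-4H-chromen-4-one
Conditions: TBAF (1.2 equiv), AcOH (1.5 equiv), THF, 0 °C
Reagents that add atoms: none
Why: Fluoride cleavage of the aryl Si–O bond, with acetic acid buffering to keep phenoxide and enolate concentrations low so that C2 (retro-oxa-Michael), the prenyl ether and both alkenes should be untouched.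

Compound list
1 | 5,7-dihydroxy-4H-chromen-4-one | O=c1ccoc2cc(O)cc(O)c12 | starting material
2 | 5-hydroxy-7-[(triisopropylsilyl)oxy]-4H-chromen-4-one | O=c1ccoc2cc(O[Si](C(C)C)(C(C)C)C(C)C)cc(O)c12 | intermediate
3 | 3-methylbut-2-en-1-ol (prenol) | CC(C)=CCO | starting material
4 | 5-[(3-methylbut-2-en-1-yl)oxy]-7-[(triisopropylsilyl)oxy]-4H-chromen-4-one | CC(C)=CCOc1cc(O[Si](C(C)C)(C(C)C)C(C)C)cc2occc(=O)c12 | intermediate
5 | 6-(2-methylbut-3-en-2-yl)-7-[(triisopropylsilyl)oxy]-4H-chromene-4,5(6H)-dione (ortho-dienone, racemic at C6) | C=CC(C)(C)C1C(=O)C2=C(C=C1O[Si](C(C)C)(C(C)C)C(C)C)OC=CC2=O | intermediate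
6 | 8-(3-methylbut-2-en-1-yl)-7-[(triisopropylsilyl)oxy]-4H-chromene-4,5(8H)-dione (para-dienone, racemic at C8) | CC(C)=CCC1C(O[Si](C(C)C)(C(C)C)C(C)C)=CC(=O)C2=C1OC=CC2=O | intermediate
7 | 5-hydroxy-8-(3-methylbut-2-en-1-yl)-7-[(triisopropylsilyl)oxy]-4H-chromen-4-one | CC(C)=CCc1c(O[Si](C(C)C)(C(C)C)C(C)C)cc(O)c2c(=O)ccoc12 | intermediate
8 | (4-hydroxyphenyl)boronic acid | OB(O)c1ccc(O)cc1 | starting material
9 | 1-bromo-3-methylbut-2-ene (prenyl bromide) | CC(C)=CCBr | starting material
10 | {4-[(3-methylbut-2-en-1-yl)oxy]phenyl}boronic acid | CC(C)=CCOc1ccc(B(O)O)cc1 | intermediate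
11 | (2S)-5-hydroxy-8-(3-methylbut-2-en-1-yl)-2-{4-[(3-methylbut-2-en-1-yl)oxy]phenyl}-7-[(triisopropylsilyl)oxy]-2,3-dihydro-4H-chromen-4-one | CC(C)=CCOc1ccc([C@@H]2CC(=O)c3c(O)cc(O[Si](C(C)C)(C(C)C)C(C)C)c(CC=C(C)C)c3O2)cc1 | intermediate
12 | (2S)-5,7-dihydroxy-8-(3-methylbut-2-en-1-yl)-2-{4-[(3-methylbut-2-en-1-yl)oxy]phenyl}-2,3-dihydro-4H-chromen-4-one | CC(C)=CCOc1ccc([C@@H]2CC(=O)c3c(O)cc(O)c(CC=C(C)C)c3O2)cc1 | target

Total step count: 6. Longest linear sequence: 5 steps (1 → 2 → 4 → 7 → 11 → 12); step 4 is a one-step branch.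

Steps most likely to fail

Step 5. Rhodium may be sequestered as an O,O-chelate by the 5-hydroxy-4-keto unit, protodeboronation of 10 may outrun insertion into the electron-rich chromone, or facial discrimination may be insufficient. The fallback removes the chelating phenol and changes the metal manifold. It sets out from 7, which is silylated at O5 (TBSOTf, 2,6-lutidine, CH2Cl2, 0 °C) to give 5-[(tert-butyldimethylsilyl)oxy]-8-(3-methylbut-2-en-1-yl)-7-[(triisopropylsilyl)oxy]-4H-chromen-4-one F1. F1 and 10 are then joined by the base-free cationic Pd(II)/pyridine-oxazoline conjugate addition (Pd(OCOCF3)2, the t-BuPyOX antipode that gives Re-face delivery, NH4PF6, H2O, ClCH2CH2Cl, 40–60 °C) to give the bis-silyl flavanone (2S)-5-[(tert-butyldimethylsilyl)oxy]-8-(3-methylbut-2-en-1-yl)-2-{4-[(3-methylbut-2-en-1-yl)oxy]phenyl}-7-[(triisopropylsilyl)oxy]-2,3-dihydro-4H-chromen-4-one F2. Removal of both silyl groups from F2 with TBAF/AcOH in THF at 0 °C comes back to the route at compound 12.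

Step 3. The ortho-dienone 5 may enolise before the Cope shift, arresting the sequence at the 6-(1,1-dimethylallyl) isomer, or the Lewis acid may cause loss of the prenyl group; the bulky silyl ether next to C8 makes both more likely. The fallback inverts the order of events so that the rearrangement is run on a flavanone, the substrate class on which this europium-catalysed para-shift is best established. It sets out from 4, which undergoes the rhodium-catalysed asymmetric 1,4-addition of 10 under the conditions of step 5 to give (2S)-5-[(3-methylbut-2-en-1-yl)oxy]-2-{4-[(3-methylbut-2-en-1-yl)oxy]phenyl}-7-[(triisopropylsilyl)oxy]-2,3-dihydro-4H-chromen-4-one F3. Eu(fod)3 in CHCl3 at 60 °C should then move only the prenyl group of the chelating 5-O-ether to C8, since the 4'-ether has no neighbouring carbonyl and is thermally inert at this temperature. This comes back to the route at compound 11.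

Step 6. C2 may epimerise during fluoride treatment through phenoxide- or enolate-triggered retro-oxa-Michael opening to the 2'-hydroxychalcone and reclosure. The fallback removes the silyl group before the stereocentre exists. It sets out from 7, which is desilylated with TBAF/AcOH in THF to give 5,7-dihydroxy-8-(3-methylbut-2-en-1-yl)-4H-chromen-4-one F4. Base-free Pd(II)/t-BuPyOX conjugate addition of 10 to F4, under acidic aqueous conditions that tolerate free phenols, then forms the stereocentre in the last operation and comes back to the route at compound 12.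

Further compounds
F1 | step 5 | 5-[(tert-butyldimethylsilyl)oxy]-8-(3-methylbut-2-en-1-yl)-7-[(triisopropylsilyl)oxy]-4H-chromen-4-one | CC(C)=CCc1c(O[Si](C(C)C)(C(C)C)C(C)C)cc(O[Si](C)(C)C(C)(C)C)c2c(=O)ccoc12
F2 | step 5 | (2S)-5-[(tert-butyldimethylsilyl)oxy]-8-(3-methylbut-2-en-1-yl)-2-{4-[(3-methylbut-2-en-1-yl)oxy]phenyl}-7-[(triisopropylsilyl)oxy]-2,3-dihydro-4H-chromen-4-one | CC(C)=CCOc1ccc([C@@H]2CC(=O)c3c(O[Si](C)(C)C(C)(C)C)cc(O[Si](C(C)C)(C(C)C)C(C)C)c(CC=C(C)C)c3O2)cc1
F3 | step 3 | (2S)-5-[(3-methylbut-2-en-1-yl)oxy]-2-{4-[(3-methylbut-2-en-1-yl)oxy]phenyl}-7-[(triisopropylsilyl)oxy]-2,3-dihydro-4H-chromen-4-one | CC(C)=CCOc1ccc([C@@H]2CC(=O)c3c(OCC=C(C)C)cc(O[Si](C(C)C)(C(C)C)C(C)C)cc3O2)cc1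
F4 | step 6 | 5,7-dihydroxy-8-(3-methylbut-2-en-1-yl)-4H-chromen-4-one | CC(C)=CCc1c(O)cc(O)c2c(=O)ccoc12
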